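## Retrosynthetic overview

1. C3–H is made last. The (3S) centre comes from a palladium-catalysed decarboxylative asymmetric protonation of the achiral tetra(allyl carbonate) of the enol form. The same operation frees the three phenols, and no step follows it.
2. The 5'-prenyl group is traced back to a 5'-bromide (Stille coupling), because the trisubstituted alkene would not survive the acidic annulation.
3. Ring C is the only ring that is built; rings A and B are bought as arenes. It is cut at O1–C2 and C4–C4a into phloroglucinol and a 2-arylacrylic acid, joined in one Friedel–Crafts acylation/oxa-Michael operation without protecting groups.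
4. Enabling feature: ring A carries O1, 5-OH and 7-OH in a 1,3,5 pattern. C4a is therefore a ring carbon flanked by two oxygenated carbons (C8a–O1 and C5–OH) of a threefold-symmetric triol in which all C–H and all O–H sites are equivalent. C2 is an unsubstituted CH2 next to the aryl-bearing C3, that is, the terminus of a 2-aryl enone.
5. The acrylic acid comes from 2-bromo-5-methoxyphenol by para-iodination and iodide-selective Stille coupling with an α-stannylacrylate.

Key step: step 5

The PHOX ligand enantiomer that delivers the proton to the enolate face giving (3S) is chosen by trial, with Meldrum's acid as proton donor.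

Numbering follows isoflavanone usage: O1, C2, C3, C4, C4a, C5 to C8 and C8a for rings A and C, and primed numbers for ring B.

## Route

Step 1
Reactants: 1 methyl propiolate
Product: 2 methyl 2-(tributylstannyl)prop-2-enoate
Conditions: Bu3SnH (1.05 equiv), Pd(PPh3)4 (2 mol %), THF, 0 °C to rt
Reagents that add atoms: tributyltin hydride, CCCC[SnH](CCCC)CCCC
Why: Palladium-catalysed syn hydrostannation of an alkynoate should deliver hydride to the β-carbon and tin to the carbon next to the ester, which gives the 1,1-disubstituted α-stannylacrylate.

Step 2
Reactants: 3 2-bromo-5-methoxyphenol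
Product: 4 2-bromo-4-iodo-5-methoxyphenol
Conditions: N-iodosuccinimide (1.0 equiv), TsOH·H2O (10 mol %), MeCN, 0 °C to rt
Reagents that add atoms: N-iodosuccinimide, O=C1CCC(=O)N1I
Why: Electrophilic aromatic iodination should take place at C4, which is para to the hydroxyl and ortho to the methoxy group, because the only other doubly activated site (C6) is wedged between the two oxygen substituents.

Step 3
Reactants: 4 2-bromo-4-iodo-5-methoxyphenol; 2 methyl 2-(tributylstannyl)prop-2-enoate
Product: 5 methyl 2-(5-bromo-4-hydroxy-2-methoxyphenyl)prop-2-enoate
Conditions: Pd(PPh3)4 (5 mol %), CuI (20 mol %), DMF, 45 °C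
Reagents that add atoms: none
Why: Copper-assisted Stille coupling should take place only at the C–I bond, since oxidative addition of zerovalent palladium to an aryl iodide is much faster than to an aryl bromide at this temperature, so that the bromide is kept as the handle for the prenyl group.

Step 4
Reactants: 5 methyl 2-(5-bromo-4-hydroxy-2-methoxyphenyl)prop-2-enoate
Product: 6 2-(5-bromo-4-hydroxy-2-methoxyphenyl)prop-2-enoic acid
Conditions: LiOH (4 equiv), THF/H2O, rt; then 1 M HCl
Reagents that add atoms: lithium hydroxide, [Li+].[OH-]
Why: Ester saponification should be clean because the phenoxide formed first pushes electron density into the acrylate and shields it from conjugate addition of hydroxide.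

Step 5
Reactants: 6 2-(5-bromo-4-hydroxy-2-methoxyphenyl)prop-2-enoic acid; 7 phloroglucinol (benzene-1,3,5-triol, anhydrous)
Product: 9 racemic 3-(5-bromo-4-hydroxy-2-methoxyphenyl)-5,7-dihydroxychroman-4-one, via aryl vinyl ketone 8 (not isolated)
Conditions: 7 (3 equiv), BF3·OEt2 (as solvent), 70 °C; then 10 % aq NaOAc, rt
Reagents that add atoms: none
Why: BF3 turns acid 6 into an acyloxyborane (acylium equivalent) that C-acylates 7 (Friedel–Crafts acylation, bond C4–C4a) to aryl vinyl ketone 8, whose carbonyl is then locked and activated in a six-membered O–BF2–O chelate with one ortho oxygen while the other ortho hydroxyl adds to the methylene terminus (oxa-Michael addition, bond O1–C2) and the resulting boron enolate is protonated at C3. The closest known reaction type is the one-pot acylation/oxa-Michael (esterification–Fries–oxa-Michael) annulation of resorcinol and phloroglucinol with crotonic, tiglic or 3,3-dimethylacrylic acid to chroman-4-ones, together with the BF3·OEt2 acylation of phloroglucinol by unprotected hydroxyarylacetic acids. Ring C closes in the 6-endo-trig mode onto an unsubstituted CH2, so that closure meets no steric penalty and the buffered work-up should drive any remaining 8 to 9. C3 is created by an uncontrolled protonation, so 9 is expected as the racemate, which is accepted because C3 is flattened in step 8 and set by the catalyst in step 9. The step needs acylation at carbon to outrun conjugate C-alkylation at the methylene carbon, one acylation only, and no attack on ring B: the dehydrating Lewis acid makes the acyl carbon the most reactive electrophile, the first acyl group deactivates ring A through chelation, and an excess of the far more nucleophilic 7 outcompetes ring B. No positional selectivity is needed at all, since the threefold symmetry of 7 makes every C–H site and both flanking hydroxyls lead to the same product, the unused ortho hydroxyl ending up as the chelated 5-OH.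

Step 6
Reactants: 9 racemic 3-(5-bromo-4-hydroxy-2-methoxyphenyl)-5,7-dihydroxychroman-4-one
Product: 10 racemic 5,7-dihydroxy-3-[4-hydroxy-2-methoxy-5-(3-methylbut-2-en-1-yl)phenyl]chroman-4-one
Conditions: tributyl(3-methylbut-2-en-1-yl)stannane (1.5 equiv), Pd(P(t-Bu)3)2 (5 mol %), degassed NMP, 80 °C
Reagents that add atoms: tributyl(3-methylbut-2-en-1-yl)stannane, CCCC[Sn](CCCC)(CCCC)CC=C(C)C
Why: Stille coupling under neutral conditions should replace bromine by the linear prenyl group, since the electron-rich bulky phosphine allows oxidative addition to the electron-rich aryl bromide, allylic stannanes transmetalate readily, and reductive elimination takes place at the less hindered primary terminus of the prenylpalladium species, while ketone, phenols and the still racemic C3 are not at risk.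

Step 7
Reactants: 10 racemic 5,7-dihydroxy-3-[4-hydroxy-2-methoxy-5-(3-methylbut-2-en-1-yl)phenyl]chroman-4-one
Product: 11 racemic tris(allyl carbonate) of 10 (allyloxycarbonyl groups on O5, O7 and O4')
Conditions: allyl chloroformate (4 equiv), pyridine (6 equiv), DMAP (10 mol %), CH2Cl2, 0 °C to rt
Reagents that add atoms: allyl chloroformate, C=CCOC(=O)Cl
Why: DMAP-catalysed O-acylation with a chloroformate should cap all three phenols, the chelated 5-OH included, which removes the acidic protons before the enolisation and installs groups that the catalyst of step 9 takes off again.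

Step 8
Reactants: 11 racemic tris(allyl carbonate) of 10
Product: 12 allyl 3-[4-(allyloxycarbonyloxy)-2-methoxy-5-(3-methylbut-2-en-1-yl)phenyl]-5,7-bis(allyloxycarbonyloxy)-2H-chromen-4-yl carbonate (achiral enol carbonate)
Conditions: KN(SiMe3)2 (1.15 equiv), THF, −78 °C; then allyl chloroformate (1.5 equiv), −78 to −40 °C
Reagents that add atoms: allyl chloroformate, C=CCOC(=O)Cl
Why: Kinetic deprotonation of the only enolisable position (C3–H, acidified by ring B) and O-acylation of the potassium enolate with a chloroformate should give the achiral enol carbonate, the low temperature holding back E1cB opening of ring C, and a carbonate shift from O5 or C-acylation at C3 would do no harm because such isomers feed the same palladium enolate in step 9.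

Step 9
Reactants: 12 achiral tetra(allyl carbonate) enol carbonate
Product: 13 (3S)-5,7-dihydroxy-3-[4-hydroxy-2-methoxy-5-(3-methylbut-2-en-1-yl)phenyl]chroman-4-one (target)
Conditions: Pd2(dba)3 (5 mol %), 4-tert-butyl-2-[2-(bis(4-trifluoromethylphenyl)phosphanyl)-5-(trifluoromethyl)phenyl]-4,5-dihydrooxazole (12.5 mol %) of the handedness that delivers the (3S) ketone, Meldrum's acid (6 equiv), THF, 25 °C; work-up and chromatography without base
Reagents that add atoms: none
Why: Palladium-catalysed decarboxylative asymmetric protonation, a reaction type shown on allyl β-keto esters of 3-arylchroman-4-ones and on allyl enol carbonates of cyclic ketones, should ionise the enol carbonate, lose CO2 and give a PHOX-bound palladium enolate whose C3 is protonated on one face under control of the chiral ligand, while the same zerovalent palladium catalyst cleaves the three aryl allyl carbonates with Meldrum's acid as allyl acceptor, so that (3S) is set in the last, nearly neutral operation.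

## Compound list

1 | methyl propiolate | C#CC(=O)OC | starting material
2 | methyl 2-(tributylstannyl)prop-2-enoate | C=C(C(=O)OC)[Sn](CCCC)(CCCC)CCCC | intermediate
3 | 2-bromo-5-methoxyphenol | COc1ccc(Br)c(O)c1 | starting material
4 | 2-bromo-4-iodo-5-methoxyphenol | COc1cc(O)c(Br)cc1I | intermediate
5 | methyl 2-(5-bromo-4-hydroxy-2-methoxyphenyl)prop-2-enoate | COC(=O)C(=C)c1cc(Br)c(O)cc1OC | intermediate
6 | 2-(5-bromo-4-hydroxy-2-methoxyphenyl)prop-2-enoic acid | OC(=O)C(=C)c1cc(Br)c(O)cc1OC | intermediate
7 | phloroglucinol | Oc1cc(O)cc(O)c1 | starting material
8 | 2-(5-bromo-4-hydroxy-2-methoxyphenyl)-1-(2,4,6-trihydroxyphenyl)prop-2-en-1-one (aryl vinyl ketone, not isolated) | C=C(C(=O)c1c(O)cc(O)cc1O)c1cc(Br)c(O)cc1OC | intermediate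
9 | racemic 3-(5-bromo-4-hydroxy-2-methoxyphenyl)-5,7-dihydroxychroman-4-one | COc1cc(O)c(Br)cc1C1COc2cc(O)cc(O)c2C1=O | intermediate
10 | racemic 5,7-dihydroxy-3-[4-hydroxy-2-methoxy-5-(3-methylbut-2-en-1-yl)phenyl]chroman-4-one | COc1cc(O)c(CC=C(C)C)cc1C1COc2cc(O)cc(O)c2C1=O | intermediate
11 | racemic tris(allyl carbonate) of 10 (O5, O7, O4') | COc1cc(OC(=O)OCC=C)c(CC=C(C)C)cc1C1COc2cc(OC(=O)OCC=C)cc(OC(=O)OCC=C)c2C1=O | intermediate
12 | achiral enol carbonate, tetra(allyl carbonate) (O4 enol, O5, O7, O4') | COc1cc(OC(=O)OCC=C)c(CC=C(C)C)cc1C1=C(OC(=O)OCC=C)c2c(OC(=O)OCC=C)cc(OC(=O)OCC=C)cc2OC1 | intermediate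
13 | (3S)-5,7-dihydroxy-3-[4-hydroxy-2-methoxy-5-(3-methylbut-2-en-1-yl)phenyl]chroman-4-one | COc1cc(O)c(CC=C(C)C)cc1[C@H]1COc2cc(O)cc(O)c2C1=O | target

Total step count: 9.
Longest linear sequence: 8 steps (steps 2 to 9, from 3 to 13).

## Steps most likely to fail

**Step 5.** Three processes may interfere:
- conjugate C-alkylation of phloroglucinol at the methylene carbon followed by lactonisation;
- acid-induced oligomerisation of the electron-rich styrene unit;
- transfer of bromine from ring B to phloroglucinol.

The fallback makes the ring C bonds one after the other by the deoxybenzoin route. It sets out from 4 and comes back at 9. Negishi-type coupling of the C–I bond of 4 with the Reformatsky reagent BrZnCH2CO2t-Bu (Pd2(dba)3, XPhos, THF, rt) should give tert-butyl 2-(5-bromo-4-hydroxy-2-methoxyphenyl)acetate F1. CF3CO2H in CH2Cl2 should free 2-(5-bromo-4-hydroxy-2-methoxyphenyl)acetic acid F2. Friedel–Crafts acylation of 7 with this acid in BF3·OEt2 should give the deoxybenzoin 2-(5-bromo-4-hydroxy-2-methoxyphenyl)-1-(2,4,6-trihydroxyphenyl)ethan-1-one F3. Paraformaldehyde with Et2NH in refluxing EtOH (α-methylenation, then oxa-Michael closure) should then lead to 9.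

**Step 9.** Facial selectivity may erode because the phenols set free in the same flask compete with Meldrum's acid as proton donors. The liberated phenoxides may also be re-allylated at oxygen.

The fallback replaces the palladium enolate by a silyl enol ether. It sets out from 10 and comes back at 13. Soft enolisation and silylation with Me3SiOTf and Et3N in CH2Cl2 at 0 °C should convert 10 in one step into the tetrakis(trimethylsilyl) derivative bearing three aryl silyl ethers and the C4 silyl enol ether F6. Catalytic enantioselective protonation of the silyl enol ether should then follow, using a BINOL-derived chiral N-triflyl thiophosphoramide and methanol as the stoichiometric proton source in toluene. Methanolysis of the aryl silyl ethers in the same flask should give 13.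

**Step 6.** Three processes may interfere:
- slow oxidative addition into the electron-rich, ortho-hydroxylated C–Br bond;
- protonolysis of the allylic stannane by the acidic ring A phenols;
- transfer of the prenyl group through its tertiary terminus.

The fallback masks the phenols before the coupling. It sets out from 9 and comes back at 10. Silylation (TBSCl, imidazole, DMF, completed with TBSOTf and 2,6-lutidine for the chelated 5-OH) should give the racemic tris(tert-butyldimethylsilyl) ether of the bromide F4. Stille coupling with tributyl(3-methylbut-2-en-1-yl)stannane (Pd(P(t-Bu)3)2, toluene, 90 °C) on this aprotic and less electron-rich substrate should give the racemic prenylated tris(silyl) ether F5. Et3N·3HF in THF should then release 10.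

## Further compounds

F1 | step 5 | tert-butyl 2-(5-bromo-4-hydroxy-2-methoxyphenyl)acetate | COc1cc(O)c(Br)cc1CC(=O)OC(C)(C)C
F2 | step 5 | 2-(5-bromo-4-hydroxy-2-methoxyphenyl)acetic acid | COc1cc(O)c(Br)cc1CC(=O)O
F3 | step 5 | 2-(5-bromo-4-hydroxy-2-methoxyphenyl)-1-(2,4,6-trihydroxyphenyl)ethan-1-one | COc1cc(O)c(Br)cc1CC(=O)c1c(O)cc(O)cc1O
F4 | step 6 | racemic tris(tert-butyldimethylsilyl) ether of 9 | COc1cc(O[Si](C)(C)C(C)(C)C)c(Br)cc1C1COc2cc(O[Si](C)(C)C(C)(C)C)cc(O[Si](C)(C)C(C)(C)C)c2C1=O
F5 | step 6 | racemic tris(tert-butyldimethylsilyl) ether of 10 | COc1cc(O[Si](C)(C)C(C)(C)C)c(CC=C(C)C)cc1C1COc2cc(O[Si](C)(C)C(C)(C)C)cc(O[Si](C)(C)C(C)(C)C)c2C1=O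
F6 | step 9 | tetrakis(trimethylsilyl) derivative of 10 (C4 silyl enol ether, achiral) | COc1cc(O[Si](C)(C)C)c(CC=C(C)C)cc1C1=C(O[Si](C)(C)C)c2c(O[Si](C)(C)C)cc(O[Si](C)(C)C)cc2OC1
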